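## The problem

Target 15, (2S)-2-(3,4-dimethoxyphenyl)-8-hydroxy-5,6,7-trimethoxychroman-4-one, is a flavanone in which dihydropyranone ring C is fused to a fully substituted benzene ring A and carries a 3,4-dimethoxyphenyl ring B on C2. Ring A bears five oxygens in a fixed order (O1 on C8a, a free hydroxyl on C8, methoxyls on C7, C6 and C5), so the C8 oxygen must stay distinguishable from its methylated neighbours and from O1 throughout. C2, of S configuration, is the only stereocentre; nothing in the molecule can relay configuration to it, so it has to be set by a catalyst or reagent and then guarded in every later step. Base endangers it, because the C3 enolate expels the C8a phenoxide in an E1cB opening of ring C and reclosure of the resulting chalcone is not stereoselective. Acid endangers it as well, because C2 is a benzylic ether carbon para to a methoxyl and the C2–O1 bond can ionise. The penta-oxygenated ring A is also easily oxidised to quinones, and the C5 methoxyl peri to the carbonyl is labile to strong Lewis acids. The enabling feature is that C4a is the only ring A carbon without an oxygen: a halogen on ring A can sit nowhere else, and it then marks exactly the carbon at which the C4–C4a bond has to form.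

## Retrosynthesis

**15 ⇒ 14.** The O–CH2 bond of a protecting group on the C8 oxygen is cut first, giving the methoxymethyl ether 14. A benzyl ether would need hydrogenolysis next to the benzylic C2–O1 bond, and a silyl ether would need fluoride, which is basic enough to open ring C. The acetal leaves under mild acid, survives organolithium reagents, and also serves as an ortho-director when ring A is built. The forward step only has to be mild enough not to ionise C2–O1.

**14 ⇒ 11.** The C4–C4a bond is cut, opening ring C to the aryl bromide / N-methoxy-N-methylamide 11. The neighbouring cut at O1–C2 (oxa-Michael closure of a hydroxychalcone) would set C2 under equilibrating conditions. The acid version of the same cut (Friedel–Crafts acylation) would expose the ionisable C2–O1 bond to strong acid. A carbanion at C4a avoids both, and the bromine that generates it can only be at C4a. The precursor is acyclic at ring C and splits into two fragments of similar size. The forward step needs bromine–lithium exchange and ring closure to be faster than any deprotonation, and needs no free ketone to exist while base is present.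

**11 ⇒ 6 + 10.** The O1–C2 ether bond is cut to give bromophenol 6 and carbinol 10. Making the other ether bond (O1–C8a) would require arylating an alcohol with a hexasubstituted, electron-rich arene. Displacing a 4-aryl β-lactone with the phenoxide would rely on a lactone whose electron-rich aryl group invites ionisation and decarboxylation. A Mitsunobu reaction of a phenol with a secondary benzylic carbinol is the standard alternative and reduces the stereochemical problem to one secondary alcohol of R configuration. The forward step must deliver clean inversion at an ionisable benzylic carbon with a di-ortho-substituted phenol, and must not dehydrate the β-hydroxy amide; the amide is chosen over an ester because its methylene is much less acidic.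

**6 ⇒ 5 ⇒ 2 ⇒ 1.** The C4a–Br bond is cut, giving phenol 5, whose single ring hydrogen is ortho to the hydroxyl. Next the C8a–O bond is cut, giving aryl ether 2 (forward: ortho-lithiation, borylation and oxidation). Finally the acetal is removed to give commercial phenol 1. A formylation / Dakin sequence would give the same oxygen but costs more steps. The order of events differentiates the two adjacent oxygens automatically: the first is already an acetal when the second appears as a free phenol. The forward lithiation must occur beside the acetal and not beside a methoxyl.

**10 ⇒ 8 + 9, 8 ⇒ 7.** The amide C–N bond is cut to hydroxy ester 8 and amine salt 9, and the carbinol C–H bond of 8 is cut to β-keto ester 7. An auxiliary-based acetate aldol would need attachment and removal of the auxiliary. Catalytic transfer hydrogenation of an aryl β-keto ester is a one-step, well-established way to a 3-aryl-3-hydroxypropanoate of predictable configuration. The forward reduction must be highly enantioselective, since no later step can correct C2.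

## Roads not taken

Alternative 1: The cut is C3–C4, with C4 as a masked acyl anion. The open-chain precursor would be a ring A aryl 1,3-dithiane whose C8a oxygen carries the C2 stereocentre and a primary sulfonate on C3. An alkyllithium base would form the dithianyl anion, which would close ring C by 6-exo-tet displacement to give (2S)-8-(benzyloxy)-2-(3,4-dimethoxyphenyl)-5,6,7-trimethoxyspiro[chromane-4,2'-[1,3]dithiane] A1.
- Merits: no carbonyl exists while base is present, so the E1cB opening of ring C is impossible on the way to A1, and the bond is made by SN2 at an unhindered primary carbon away from the stereocentre.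
- Weak points:
  - The dithiane sits between two ortho substituents on a hexasubstituted ring, so the anion is slow to form and hindered.
  - The base has other targets: the doubly activated benzylic C2–H, and E2 elimination of the β-aryloxy sulfonate.
  - The C2 aryl ether still has to be made, now from a 1,2-diol derivative.
  - Ring A needs a formyl group at C4a in addition to its oxygens.
  - The dithioketal of A1 must be hydrolysed with thiophilic salts such as Hg(ClO4)2 or with oxidants, both poorly matched to a penta-oxygenated arene. The benzyl ether of A1 then has to be removed over Pd/C, which sulfur residues poison.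
- Comparison: in shielding the product from base the road through A1 is at least as safe as the chosen plan, which relies on a chelated adduct surviving until the quench. The chosen plan offers instead the ketone directly, one mild deprotection, and a route several steps shorter.

Alternative 2: The cut goes through ring A itself, across C8–C8a, back to a cyclobutenone made from a squaric ester. Heating a 4-alkenyl-4-methoxycyclobutenone, whose alkenyl group is the C4a=C8a enol ether of a preformed chiral dihydropyran, would open the four-membered ring to a dienylketene. 6π-Electrocyclisation would form C8–C8a, and tautomerisation would give (2S)-2,4-cis-4-(tert-butyldimethylsilyloxy)-2-(3,4-dimethoxyphenyl)-5,6,7-trimethoxychroman-8-ol A2.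
- Merits: every ring A carbon of A2 from C5 to C8 derives from a defined cyclobutenone carbon, so the substitution pattern is programmed. The C8 hydroxyl of A2 emerges free and already differentiated from the methoxyls. In protecting-group economy this is better than the chosen plan, which spends two operations on the acetal. No organolithium meets an enolisable carbonyl.
- Weak points:
  - The stereocentre has to be built into a metallated 2-aryl-4-silyloxydihydropyran, a much harder fragment than one carbinol.
  - A second stereocentre at C4 is made only to be destroyed.
  - From A2 the silyl ether must be removed and the benzylic alcohol oxidised in the presence of a free phenol para to a methoxyl, a motif that goes to quinones easily. The unprotected hydroxyl that is the merit of the route would probably have to be protected after all.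
  - The sequence is long.
- Comparison: since ring A is available here from a commercial phenol in three steps, programmed construction of that ring buys little. The chosen plan is shorter than the road through A2 and needs no redox adjustment at C4.

Alternative 3: Both O1–C8a and C4–C4a are cut in one operation. A ring A aryne across C4a and C8a, released from an ortho-halo aryl sulfonate by i-PrMgCl·LiCl, would be attacked at C8a by the magnesium alkoxide of (3S)-3-(3,4-dimethoxyphenyl)-3-hydroxy-N-methoxy-N-methylpropanamide A3. The resulting C4a carbanion would acylate the amide to give (2S)-2-(3,4-dimethoxyphenyl)-5,6,7-trimethoxy-8-(4,4,5,5-tetramethyl-1,3,2-dioxaborolan-2-yl)chroman-4-one A4. Oxidation of the C–B bond of A4 would finish the synthesis.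
- Merits: it is the most convergent plan, with two bonds and ring C formed in one step. The aryl–oxygen bond is made at the arene, so the C–O bond of carbinol A3 is never broken and the configuration is retained without any substitution at an ionisable benzylic carbon. This is a real advantage over the chosen plan, whose Mitsunobu step is its stereochemically weakest link. The boryl group of A4 also replaces a protecting group at C8.
- Weak points:
  - The aryne precursor is a hexasubstituted benzene with a boronic ester, three methoxyls and two adjacent leaving groups. It is no easier to make than anything in the chosen route, and the boronic ester must survive the exchange reagent.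
  - Magnesium alkoxides of secondary alcohols are sluggish aryne traps, and the β-alkoxide of A3 can fragment by retro-aldol.
  - The regiochemistry rests on two directing effects in a fully substituted aryne.
  - The final alkaline peroxide oxidation of A4 exposes a finished flavanone to base.
- Comparison: if it worked, the road through A4 would be shorter and safer at C2. The chosen plan offers instead close precedent for each bond formation and a regiochemistry fixed by a bromine that can be in only one place.

Key step: step 7

Assumption: β-keto ester 7 is taken as a catalogue compound; if it had to be made, one Claisen condensation of the corresponding acetophenone with a dialkyl carbonate would supply it.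

## Route

Step 1
Reactants: 1 2,3,4-trimethoxyphenol
Product: 2 1,2,3-trimethoxy-4-(methoxymethoxy)benzene
Conditions: NaH, MOMCl, THF/DMF, 0 °C to rt
Reagents that add atoms: chloromethyl methyl ether (MOMCl), COCCl
Why: Williamson O-alkylation of the sodium phenoxide; the methoxymethyl ether protects the future C8 oxygen and is the strongest ortho-director on the ring for the next step.

Step 2
Reactants: 2 1,2,3-trimethoxy-4-(methoxymethoxy)benzene
Product: 5 3,4,5-trimethoxy-2-(methoxymethoxy)phenol, via ortho-lithiated ether 3 (not isolated), via dimethyl arylboronate 4 (not isolated)
Conditions: n-BuLi, TMEDA, THF, 0 °C; B(OMe)3, −78 °C to rt; 30% H2O2, aq NaOH, 0 °C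
Reagents that add atoms: hydrogen peroxide, OO
Why: Directed ortho-metalation: the chelating acetal outranks the flanked methoxyls as director, so the hydrogen beside it is removed to give 3. Borylation to 4 and ipso-hydroxylation (boron-to-oxygen aryl migration with alkaline peroxide) then install the oxygen that becomes O1.

Step 3
Reactants: 5 3,4,5-trimethoxy-2-(methoxymethoxy)phenol
Product: 6 2-bromo-3,4,5-trimethoxy-6-(methoxymethoxy)phenol
Conditions: NBS, i-Pr2NH (cat.), CH2Cl2, −78 to 0 °C
Reagents that add atoms: N-bromosuccinimide (NBS), O=C1CCC(=O)N1Br
Why: Electrophilic bromination of a phenol; the ring has one unsubstituted position, ortho to the free hydroxyl, so bromine can enter only at the future C4a. Amine-catalysed NBS at low temperature keeps the medium non-acidic for the acetal.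

Step 4
Reactants: 7 ethyl 3-(3,4-dimethoxyphenyl)-3-oxopropanoate
Product: 8 ethyl (3R)-3-(3,4-dimethoxyphenyl)-3-hydroxypropanoate
Conditions: RuCl(p-cymene)[(R,R)-TsDPEN] (1 mol%), HCO2H/Et3N (5:2 azeotrope), DMF, 40 °C
Reagents that add atoms: none
Why: Noyori asymmetric transfer hydrogenation of an aryl ketone; aryl β-keto esters are established substrates. The hydride is delivered to the carbonyl face fixed by the CH/π contact between the p-cymene ligand and the aryl ring, which with the (R,R) ligand and this substituent pattern (aryl ranks above CH2) should give the R carbinol.

Step 5
Reactants: 8 ethyl (3R)-3-(3,4-dimethoxyphenyl)-3-hydroxypropanoate; 9 N,O-dimethylhydroxylamine hydrochloride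
Product: 10 (3R)-3-(3,4-dimethoxyphenyl)-3-hydroxy-N-methoxy-N-methylpropanamide
Conditions: i-PrMgCl, THF, −20 to 0 °C
Reagents that add atoms: none
Why: Weinreb aminolysis of an ester by the chloromagnesium amide formed in the flask from 9 and i-PrMgCl; the carbinol travels as its magnesium alkoxide and its configuration is not involved.

Step 6
Reactants: 6 2-bromo-3,4,5-trimethoxy-6-(methoxymethoxy)phenol; 10 (3R)-3-(3,4-dimethoxyphenyl)-3-hydroxy-N-methoxy-N-methylpropanamide
Product: 11 (3S)-3-[2-bromo-3,4,5-trimethoxy-6-(methoxymethoxy)phenoxy]-3-(3,4-dimethoxyphenyl)-N-methoxy-N-methylpropanamide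
Conditions: PPh3, DIAD, toluene, 0 °C to rt
Reagents that add atoms: none
Why: Mitsunobu etherification: the carbinol is activated as its oxyphosphonium ion and displaced by the phenoxide of 6, whose acidity is raised by the ortho bromine, in an SN2 step with inversion (R carbinol to S aryl ether, the priority order O > aryl > CH2 being unchanged). The weakly acidic amide methylene, the non-polar solvent and the low temperature are chosen to hold back elimination and ionisation.

Step 7
Reactants: 11 (3S)-3-[2-bromo-3,4,5-trimethoxy-6-(methoxymethoxy)phenoxy]-3-(3,4-dimethoxyphenyl)-N-methoxy-N-methylpropanamide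
Product: 14 (2S)-2-(3,4-dimethoxyphenyl)-5,6,7-trimethoxy-8-(methoxymethoxy)chroman-4-one, via aryllithium 12 (not isolated), via lithium hemiaminal chelate 13 (not isolated)
Conditions: t-BuLi (2.1 equiv), THF, −78 °C; sat. aq NH4Cl, −78 °C to rt
Reagents that add atoms: none
Why: Parham-type cycloacylation: t-BuLi exchanges the C4a bromine almost instantly at this temperature, the second equivalent destroying the tert-butyl bromide so that the exchange cannot reverse, and aryllithium 12 adds to the amide carbonyl five atoms away. The closure is 6-exo-trig and forms the C4–C4a bond and ring C; the closest known reaction type is the halogen–lithium exchange / intramolecular acylation of 3-(2-bromoaryloxy)propanoic acid derivatives to chroman-4-ones. Adduct 13 is held as a five-membered lithium chelate between the alkoxide and the N-methoxy oxygen and should not collapse before the cold NH4Cl quench, so no ketone coexists with base and neither over-addition nor enolate-driven opening of ring C can take place. No stereocentre is created in 14, since the hemiaminal carbon of 13 becomes the carbonyl carbon, and C2 is not touched and keeps its S configuration. Regioselectivity is not in question because the bromine occupies the only oxygen-free carbon of ring A. The selectivity that is needed is chemoselectivity: exchange and closure must precede deprotonation at the amide methylene, which would expel the C8a aryloxide, and precede direct addition of t-BuLi to the amide. The high rate of bromine–lithium exchange, the low temperature and the intramolecular six-membered approach secure this, and the acetal and methyl ethers are inert to the reagent.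

Step 8
Reactants: 14 (2S)-2-(3,4-dimethoxyphenyl)-5,6,7-trimethoxy-8-(methoxymethoxy)chroman-4-one
Product: 15 (2S)-2-(3,4-dimethoxyphenyl)-8-hydroxy-5,6,7-trimethoxychroman-4-one
Conditions: HCl (cat.), MeOH, 0 °C to rt
Reagents that add atoms: none
Why: Acid-catalysed acetal exchange (methanolysis) removes the methoxymethyl group as dimethoxymethane. The conditions are mild enough to leave the methyl ethers, the ketone and the C2–O1 bond alone, and no base is involved, so the S configuration should be retained.

## Compound list

1 | 2,3,4-trimethoxyphenol | COc1ccc(O)c(OC)c1OC | starting material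
2 | 1,2,3-trimethoxy-4-(methoxymethoxy)benzene | COCOc1ccc(OC)c(OC)c1OC | intermediate
3 | [3,4,5-trimethoxy-2-(methoxymethoxy)phenyl]lithium | [Li]c1cc(OC)c(OC)c(OC)c1OCOC | intermediate
4 | dimethyl [3,4,5-trimethoxy-2-(methoxymethoxy)phenyl]boronate | COB(OC)c1cc(OC)c(OC)c(OC)c1OCOC | intermediate
5 | 3,4,5-trimethoxy-2-(methoxymethoxy)phenol | COCOc1c(O)cc(OC)c(OC)c1OC | intermediate
6 | 2-bromo-3,4,5-trimethoxy-6-(methoxymethoxy)phenol | COCOc1c(O)c(Br)c(OC)c(OC)c1OC | intermediate
7 | ethyl 3-(3,4-dimethoxyphenyl)-3-oxopropanoate | CCOC(=O)CC(=O)c1ccc(OC)c(OC)c1 | starting material
8 | ethyl (3R)-3-(3,4-dimethoxyphenyl)-3-hydroxypropanoate | COc1ccc([C@H](O)CC(=O)OCC)cc1OC | intermediate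
9 | N,O-dimethylhydroxylamine hydrochloride | CNOC.Cl | starting material
10 | (3R)-3-(3,4-dimethoxyphenyl)-3-hydroxy-N-methoxy-N-methylpropanamide | COc1ccc([C@H](O)CC(=O)N(C)OC)cc1OC | intermediate
11 | (3S)-3-[2-bromo-3,4,5-trimethoxy-6-(methoxymethoxy)phenoxy]-3-(3,4-dimethoxyphenyl)-N-methoxy-N-methylpropanamide | COc1ccc([C@@H](Oc2c(Br)c(OC)c(OC)c(OC)c2OCOC)CC(=O)N(C)OC)cc1OC | intermediate
12 | {2-[(1S)-1-(3,4-dimethoxyphenyl)-3-[methoxy(methyl)amino]-3-oxopropoxy]-4,5,6-trimethoxy-3-(methoxymethoxy)phenyl}lithium | COc1ccc([C@@H](Oc2c([Li])c(OC)c(OC)c(OC)c2OCOC)CC(=O)N(C)OC)cc1OC | intermediate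
13 | lithium (2S)-2-(3,4-dimethoxyphenyl)-5,6,7-trimethoxy-4-[methoxy(methyl)amino]-8-(methoxymethoxy)chroman-4-olate (configuration at C4 not defined) | COc1ccc([C@@H]2CC(O[Li])(N(C)OC)c3c(c(OCOC)c(OC)c(OC)c3OC)O2)cc1OC | intermediate
14 | (2S)-2-(3,4-dimethoxyphenyl)-5,6,7-trimethoxy-8-(methoxymethoxy)chroman-4-one | COc1ccc([C@@H]2CC(=O)c3c(c(OCOC)c(OC)c(OC)c3OC)O2)cc1OC | intermediate
15 | (2S)-2-(3,4-dimethoxyphenyl)-8-hydroxy-5,6,7-trimethoxychroman-4-one | COc1ccc([C@@H]2CC(=O)c3c(c(O)c(OC)c(OC)c3OC)O2)cc1OC | target

## Step count and risks

Total step count: 8. Longest linear sequence: 6 steps (steps 1, 2, 3, 6, 7, 8 from phenol 1); the second branch (steps 4 and 5) joins at step 6.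

**Step 7 (key step).** The most likely failure is proton transfer instead of carbonyl addition. The aryllithium or the alkyllithium may remove a hydrogen from the C3 methylene (or the benzylic C2–H), and the resulting enolate would expel the C8a aryloxide and sever the ether. A hindered aryllithium flanked by two oxygens could also close slowly enough for this to compete.

The fallback replaces the amide by a carboxylate, whose α-hydrogens cannot be removed without forming a dianion. It sets out from 11. Reduction with i-Bu2AlH at −78 °C should give (3S)-3-[2-bromo-3,4,5-trimethoxy-6-(methoxymethoxy)phenoxy]-3-(3,4-dimethoxyphenyl)propanal F1. Buffered chlorite oxidation (NaClO2, NaH2PO4, 2-methyl-2-butene) should then give (3S)-3-[2-bromo-3,4,5-trimethoxy-6-(methoxymethoxy)phenoxy]-3-(3,4-dimethoxyphenyl)propanoic acid F2. One equivalent of n-BuLi would convert it into lithium (3S)-3-[2-bromo-3,4,5-trimethoxy-6-(methoxymethoxy)phenoxy]-3-(3,4-dimethoxyphenyl)propanoate F3, and t-BuLi would then effect exchange and closure onto the carboxylate. The resulting geminal dilithium diolate releases the ketone only on quench, and the route is rejoined at 14.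

**Step 6.** Three processes threaten the Mitsunobu coupling:
- elimination of the activated carbinol to the cinnamamide, by E2 with the hydrazide anion or by E1 through the electron-rich benzylic cation;
- erosion of configuration through an ion-pair pathway at that same benzylic carbon;
- slow substitution by a phenol with two ortho substituents, which gives the first two more time.

The fallback uses a carbinol with no acidic hydrogen beside the reacting carbon. It sets out from 6. The coupling partner is (1R)-1-(3,4-dimethoxyphenyl)but-3-en-1-ol F4, obtained by asymmetric allylboration of 3,4-dimethoxybenzaldehyde with the antipode of Ipc2B(allyl) that delivers the R alcohol. Its Mitsunobu coupling with 6 should give 1-bromo-2-{[(1S)-1-(3,4-dimethoxyphenyl)but-3-en-1-yl]oxy}-4,5,6-trimethoxy-3-(methoxymethoxy)benzene F5. Dihydroxylation and cleavage (OsO4 cat., NMO; then NaIO4) would give aldehyde F1, chlorite oxidation acid F2, and carbodiimide coupling with 9 (EDC·HCl, HOBt, i-Pr2NEt) returns to the route at 11.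

**Step 2.** The risk is lithiation beside the terminal methoxyl instead of beside the acetal, or incomplete lithiation of a crowded, electron-rich ring; either would give the wrong or no phenol. The fallback fixes the regiochemistry by phenol-directed ortho-formylation. It sets out from 1. MgCl2, Et3N and paraformaldehyde in hot MeCN should give 2-hydroxy-3,4,5-trimethoxybenzaldehyde F6. Methoxymethylation (NaH, MOMCl) gives 3,4,5-trimethoxy-2-(methoxymethoxy)benzaldehyde F7. Baeyer–Villiger (Dakin-type) oxidation with mCPBA gives 3,4,5-trimethoxy-2-(methoxymethoxy)phenyl formate F8, and methanolysis (K2CO3, MeOH) returns to the route at 5.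

**Step 3.** The risk is oxidation of the very electron-rich free phenol to a quinone by the brominating agent, or acid-induced loss of the acetal. The fallback brominates after the phenol has been capped. It sets out from 5. Mitsunobu coupling with 10 should give (3S)-3-(3,4-dimethoxyphenyl)-N-methoxy-N-methyl-3-[3,4,5-trimethoxy-2-(methoxymethoxy)phenoxy]propanamide F9. Its single free ring A position, activated by two ortho oxygens and one para oxygen, should be brominated by buffered NBS in preference to ring B, which returns to the route at 11.

## Further compounds

F1 | step 7 | (3S)-3-[2-bromo-3,4,5-trimethoxy-6-(methoxymethoxy)phenoxy]-3-(3,4-dimethoxyphenyl)propanal | COc1ccc([C@@H](Oc2c(Br)c(OC)c(OC)c(OC)c2OCOC)CC=O)cc1OC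
F2 | step 7 | (3S)-3-[2-bromo-3,4,5-trimethoxy-6-(methoxymethoxy)phenoxy]-3-(3,4-dimethoxyphenyl)propanoic acid | COc1ccc([C@@H](Oc2c(Br)c(OC)c(OC)c(OC)c2OCOC)CC(=O)O)cc1OC
F3 | step 7 | lithium (3S)-3-[2-bromo-3,4,5-trimethoxy-6-(methoxymethoxy)phenoxy]-3-(3,4-dimethoxyphenyl)propanoate | COc1ccc([C@@H](Oc2c(Br)c(OC)c(OC)c(OC)c2OCOC)CC(=O)[O-])cc1OC.[Li+]
F4 | step 6 | (1R)-1-(3,4-dimethoxyphenyl)but-3-en-1-ol | COc1ccc([C@H](O)CC=C)cc1OC
F5 | step 6 | 1-bromo-2-{[(1S)-1-(3,4-dimethoxyphenyl)but-3-en-1-yl]oxy}-4,5,6-trimethoxy-3-(methoxymethoxy)benzene | COc1ccc([C@@H](Oc2c(Br)c(OC)c(OC)c(OC)c2OCOC)CC=C)cc1OC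
F6 | step 2 | 2-hydroxy-3,4,5-trimethoxybenzaldehyde | COc1cc(C=O)c(O)c(OC)c1OC
F7 | step 2 | 3,4,5-trimethoxy-2-(methoxymethoxy)benzaldehyde | COCOc1c(C=O)cc(OC)c(OC)c1OC
F8 | step 2 | 3,4,5-trimethoxy-2-(methoxymethoxy)phenyl formate | COCOc1c(OC=O)cc(OC)c(OC)c1OC
F9 | step 3 | (3S)-3-(3,4-dimethoxyphenyl)-N-methoxy-N-methyl-3-[3,4,5-trimethoxy-2-(methoxymethoxy)phenoxy]propanamide | COc1ccc([C@@H](Oc2cc(OC)c(OC)c(OC)c2OCOC)CC(=O)N(C)OC)cc1OC
A1 | alternative 1 | (2S)-8-(benzyloxy)-2-(3,4-dimethoxyphenyl)-5,6,7-trimethoxyspiro[chromane-4,2'-[1,3]dithiane] | COc1ccc([C@@H]2CC3(SCCCS3)c3c(c(OCc4ccccc4)c(OC)c(OC)c3OC)O2)cc1OC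
A2 | alternative 2 | (2S)-2,4-cis-4-(tert-butyldimethylsilyloxy)-2-(3,4-dimethoxyphenyl)-5,6,7-trimethoxychroman-8-ol | COc1ccc([C@@H]2C[C@H](O[Si](C)(C)C(C)(C)C)c3c(c(O)c(OC)c(OC)c3OC)O2)cc1OC
A3 | alternative 3 | (3S)-3-(3,4-dimethoxyphenyl)-3-hydroxy-N-methoxy-N-methylpropanamide | COc1ccc([C@@H](O)CC(=O)N(C)OC)cc1OC
A4 | alternative 3 | (2S)-2-(3,4-dimethoxyphenyl)-5,6,7-trimethoxy-8-(4,4,5,5-tetramethyl-1,3,2-dioxaborolan-2-yl)chroman-4-one | COc1ccc([C@@H]2CC(=O)c3c(c(B4OC(C)(C)C(C)(C)O4)c(OC)c(OC)c3OC)O2)cc1OC
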